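**Retrosynthetic overview**
- C4–O bond and the only stereocentre come last. Oleiferinone is traced back to the bis(methyl enol ether) of the parent β‑triketone. A chiral dioxirane (organocatalytic) epoxidises its free enol‑ether C=C on one face, and hydrolysis follows in the same flask.
- C2–acyl bond: the bis(enol ether) comes from lithiated 1,5‑dimethoxycyclohexa‑1,4‑diene and methyl 13‑phenyltridecanoate, followed by base conjugation.
- Chain: sp3–sp3 coupling (C11–C12) of methyl 11‑bromoundecanoate with 2‑phenylethylmagnesium chloride.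
- Rings: none is formed. The carbocycle is bought at the 1,3‑dione oxidation level as the Birch‑type diene, and the phenyl ring comes with the Grignard reagent. No protecting groups are used.

Assumption: the target is one enol tautomer of (S)‑4‑hydroxy‑2‑(13‑phenyltridecanoyl)cyclohexane‑1,3‑dione ([C@H] in the given SMILES reads as S), and compounds 1, 2, 4 and the L‑series Shi ketone are taken as purchasable.

**Step 1**
Reactants: 1 methyl 11‑bromoundecanoate; 2 2‑phenylethylmagnesium chloride (1.0 M in THF, 1.3 equiv)
Product: 3 methyl 13‑phenyltridecanoate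
Conditions: Li2CuCl4 (3 mol %), NMP (4 equiv), THF, 0 °C → rt, slow addition of 2
Reagents that add atoms: none
Why: Kochi‑type Cu‑catalysed sp3–sp3 cross‑coupling, in which the alkylcuprate formed in the flask displaces the primary bromide much faster than the Grignard reagent adds to the ester when NMP is present; no stereocentre is formed.

**Step 2**
Reactants: 4 1,5‑dimethoxycyclohexa‑1,4‑diene (2.3 equiv); 3 methyl 13‑phenyltridecanoate (1.0 equiv)
Product: 7 1‑(2,6‑dimethoxycyclohexa‑1,5‑dien‑1‑yl)‑13‑phenyltridecan‑1‑one, via lithiated diene 5 (not isolated), via skipped dienyl ketone 6 (not isolated)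
Conditions: t‑BuLi (2.2 equiv), THF, −78 °C, 1 h; 3, −78 → −30 °C; MeOH, 0 °C → rt, 2 h; pH 7 buffer; Ar, degassed solvents, Et3N‑washed silica
Reagents that add atoms: none
Why: Claisen‑type acylation of a cyclohexadienyl‑lithium at its central carbon (the CH2 between the two enol‑ether carbons is the known metalation and alkylation site of 4); the second equivalent of 5 deprotonates the very acidic ketone 6 at once and so blocks over‑addition, and LiOMe/MeOH then equilibrates 6 to the conjugated push–pull isomer 7; no stereocentre is formed.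

**Step 3**
Reactants: 7 1‑(2,6‑dimethoxycyclohexa‑1,5‑dien‑1‑yl)‑13‑phenyltridecan‑1‑one
Product: 10 oleiferinone, (S)‑3,6‑dihydroxy‑2‑(13‑phenyltridecanoyl)cyclohex‑2‑en‑1‑one, via methoxy epoxide 8 (not isolated), via hydroxy methoxy enone 9 (not isolated)
Conditions: ent‑Shi ketone (1,2:4,5‑di‑O‑isopropylidene‑β‑L‑erythro‑2,3‑hexodiulo‑2,6‑pyranose, 30 mol %), Oxone (1.4 equiv) and K2CO3 added in parallel, Bu4NHSO4 (5 mol %), Na2B4O7/Na2EDTA buffer (pH 10.5), MeCN–DMM 1:2, −5 °C, 2 h; Na2SO3; then 1 M H2SO4 to pH 1, THF, rt, 2 h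
Reagents that add atoms: Oxone (active component potassium peroxymonosulfate), [K+].[O-]S(=O)(=O)OO; water, O
Why: Proposed new method: catalytic enantioselective α′‑hydroxylation of a β‑triketone through its cross‑conjugated bis(enol ether), in which the electrophilic dioxirane made from the ketone catalyst and KHSO5 should attack only the electron‑rich trisubstituted C5=C6 enol ether of 7 (the tetrasubstituted C1=C2 is a deactivated, hindered push–pull alkene), through the usual spiro transition state in which C5–H and not the ring CH2 faces the catalyst's dioxolane, so that the L‑series ketone gives the (S) carbinol carbon (the D‑series ketone gives the (R,R)‑oxide from 1‑phenylcyclohexene, which has the same substitution geometry); the 2‑methoxyoxirane 8 opens at its acetal carbon with the new C–O bond kept, water adds and MeOH leaves to give 9 (water attack at the vinylogous position gives a regioisomeric enol ether that converges), and acid hydrolysis of the doubly activated vinylogous ester gives 10 without touching the stereocentre; the closest known reaction types are the Shi epoxidation of silyl enol ethers, enol esters and conjugated dienes and the Rubottom oxidation, none of which has been shown on alkoxydienes of the 2‑acyl‑1,3‑dione type.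

**Compound list**
1 | methyl 11‑bromoundecanoate | COC(=O)CCCCCCCCCCBr | starting material
2 | 2‑phenylethylmagnesium chloride | Cl[Mg]CCc1ccccc1 | starting material
3 | methyl 13‑phenyltridecanoate | COC(=O)CCCCCCCCCCCCc1ccccc1 | intermediate
4 | 1,5‑dimethoxycyclohexa‑1,4‑diene | COC1=CCC=C(OC)C1 | starting material
5 | (2,6‑dimethoxycyclohexa‑2,5‑dien‑1‑yl)lithium (lithiated diene, not isolated) | [Li]C1C(OC)=CCC=C1OC | intermediate
6 | 1‑(2,6‑dimethoxycyclohexa‑2,5‑dien‑1‑yl)‑13‑phenyltridecan‑1‑one (skipped dienyl ketone, first formed as its lithium enolate, not isolated) | O=C(CCCCCCCCCCCCc1ccccc1)C1C(OC)=CCC=C1OC | intermediate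
7 | 1‑(2,6‑dimethoxycyclohexa‑1,5‑dien‑1‑yl)‑13‑phenyltridecan‑1‑one | O=C(CCCCCCCCCCCCc1ccccc1)C1=C(OC)CCC=C1OC | intermediate
8 | 1‑[(1R,6S)‑1,3‑dimethoxy‑7‑oxabicyclo[4.1.0]hept‑2‑en‑2‑yl]‑13‑phenyltridecan‑1‑one (methoxy epoxide, not isolated) | O=C(CCCCCCCCCCCCc1ccccc1)C1=C(OC)CC[C@@H]2O[C@]12OC | intermediate
9 | (S)‑6‑hydroxy‑3‑methoxy‑2‑(13‑phenyltridecanoyl)cyclohex‑2‑en‑1‑one (hydroxy methoxy enone, not isolated) | O=C(CCCCCCCCCCCCc1ccccc1)C1=C(OC)CC[C@H](O)C1=O | intermediate
10 | oleiferinone, (S)‑3,6‑dihydroxy‑2‑(13‑phenyltridecanoyl)cyclohex‑2‑en‑1‑one | O=C(CCCCCCCCCCCCc1ccccc1)C1=C(O)CC[C@H](O)C1=O | target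

**Count**
Total steps: 3. Longest linear sequence: 3 (1 → 3 → 7 → 10).

**Steps most likely to fail, with fallbacks**

Step 3 (the new step) carries four risks:
- uncatalysed racemic oxidation of the electron‑rich enol ether by Oxone;
- a lower ee, because OMe is small and the twisted acyl group crowds C6;
- over‑oxidation of the triketonate at C2;
- partial hydrolysis of 7 before oxidation.

The ee is checked by chiral HPLC on 10 and can be raised by recrystallisation. The fallback uses known chemistry and sets out from 7.
- Dimethyldioxirane in wet acetone at −20 °C gives the racemic methoxy epoxide F1. It hydrolyses in the flask to the racemic hydroxy methoxy enone F2.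
- An isothiourea‑catalysed acylative kinetic resolution follows: HyperBTM 2 mol %, isobutyric anhydride 0.6 equiv, i‑Pr2NEt, toluene, 0 °C. The catalyst enantiomer is chosen so that the (R)‑alcohol reacts faster. This converts that antipode into the (R)‑isobutyrate F3 and leaves the (S)‑alcohol, which is separated by chromatography.
- The fallback comes back to the route at 9. 1 M H2SO4/THF then takes 9 to 10. The yield ceiling is 50 %.

Step 2 carries three risks:
- 5 may deprotonate the ester α‑CH2 instead of adding to the carbonyl;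
- some attack may occur through a terminal carbon of the dienyl anion;
- 6 and 7 may aromatise in air.

The fallback sets out from 3.
- DIBAL‑H (1.05 equiv, CH2Cl2, −78 °C) gives 13‑phenyltridecanal F4.
- Addition of 5 (1.2 equiv, made from 4 as above, THF, −78 °C) to this far more electrophilic carbonyl gives the racemic dienyl carbinol F5.
- Parikh–Doering oxidation (SO3·pyridine, DMSO, Et3N, 0 °C; non‑acidic, so the enol ethers survive) removes that stereocentre.
- The fallback comes back to the route at 6. Catalytic DBU completes the conjugation to 7.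

Step 1 carries three risks: Grignard homocoupling, β‑hydride loss, and some attack on the ester. The fallback sets out from 1.
- PPh3 in refluxing MeCN gives the phosphonium bromide F6.
- NaHMDS (THF, −78 °C) gives the ylide F7.
- Wittig reaction with phenylacetaldehyde gives the (Z)‑alkenoate F8.
- Hydrogenation (H2, Pd/C, EtOAc) comes back to the route at 3.

**Further compounds**
F1 | step 3 | racemic 1‑(1,3‑dimethoxy‑7‑oxabicyclo[4.1.0]hept‑2‑en‑2‑yl)‑13‑phenyltridecan‑1‑one | O=C(CCCCCCCCCCCCc1ccccc1)C1=C(OC)CCC2OC12OC
F2 | step 3 | racemic 6‑hydroxy‑3‑methoxy‑2‑(13‑phenyltridecanoyl)cyclohex‑2‑en‑1‑one | O=C(CCCCCCCCCCCCc1ccccc1)C1=C(OC)CCC(O)C1=O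
F3 | step 3 | (R)‑4‑methoxy‑2‑oxo‑3‑(13‑phenyltridecanoyl)cyclohex‑3‑en‑1‑yl 2‑methylpropanoate | O=C(CCCCCCCCCCCCc1ccccc1)C1=C(OC)CC[C@@H](OC(=O)C(C)C)C1=O
F4 | step 2 | 13‑phenyltridecanal | O=CCCCCCCCCCCCCc1ccccc1
F5 | step 2 | racemic 1‑(2,6‑dimethoxycyclohexa‑2,5‑dien‑1‑yl)‑13‑phenyltridecan‑1‑ol | OC(CCCCCCCCCCCCc1ccccc1)C1C(OC)=CCC=C1OC
F6 | step 1 | (11‑methoxy‑11‑oxoundecyl)triphenylphosphonium bromide | COC(=O)CCCCCCCCCC[P+](c1ccccc1)(c1ccccc1)c1ccccc1.[Br-]
F7 | step 1 | methyl 11‑(triphenyl‑λ5‑phosphanylidene)undecanoate | COC(=O)CCCCCCCCCC=P(c1ccccc1)(c1ccccc1)c1ccccc1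
F8 | step 1 | methyl (Z)‑13‑phenyltridec‑11‑enoate | COC(=O)CCCCCCCCC/C=C\Cc1ccccc1
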